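Isochromene numbering (C1, O2, C3, C4, C4a, C5–C8, C8a) is used. The cyclohexenone ring is cut into two three-carbon units: C4a=C8a–C8, taken from a 4-chloro-3-formyl-2H-pyran, and C5–C6–C7, taken from an (R)-malic acid derivative as the redox-active ester of a 3-silyloxy-4-oxopentanoic acid. In one flask a nickel-catalysed decarboxylative alkenylation joins C5 to C4a and a carbene-catalysed aldehyde–ketone benzoin joins C8 to C7. The step exploits the α-ketol of ring carbons C8 (ketone) and C7 (tertiary carbinol) and the C4a=C8a double bond shared by the pyran and carbocyclic rings; the C6 silyloxy stereocentre sets C7. Esterification at O6 and acidolysis finish the synthesis.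

Key step: step 14

Remark: both stereocentres are R, which places the C6 acyloxy oxygen and the C7 hydroxyl cis on the ring; the route is built for this cis-(6R,7R) arrangement.
Assumption: compounds 11 (the acetonide of (R)-malic acid) and 17 are bought as catalogue chemicals.

**Pyran fragment**

Step 1
Reactants: 1 3-[(tert-butyldimethylsilyl)oxy]propanal; 2 3,3-diethoxyprop-1-yne
Product: 4 1-[(tert-butyldimethylsilyl)oxy]-6,6-diethoxyhex-4-yn-3-ol (racemic), via lithium acetylide 3 (not isolated)
Conditions: 2, n-BuLi, THF, −78 °C; then 1, −78 → 0 °C; aq NH4Cl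
Reagents that add atoms: none
Why: 1,2-addition of a lithium acetylide to an aldehyde; the carbinol centre is oxidised in the next step, so its configuration is irrelevant.

Step 2
Reactants: 4 1-[(tert-butyldimethylsilyl)oxy]-6,6-diethoxyhex-4-yn-3-ol
Product: 5 1-[(tert-butyldimethylsilyl)oxy]-6,6-diethoxyhex-4-yn-3-one
Conditions: Dess–Martin periodinane, CH2Cl2, 0 °C → rt
Reagents that add atoms: none
Why: Dess–Martin oxidation of a propargylic alcohol to the ynone under conditions that leave the silyl ether and acetal intact.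

Step 3
Reactants: 5 1-[(tert-butyldimethylsilyl)oxy]-6,6-diethoxyhex-4-yn-3-one
Product: 8 4-oxo-5,6-dihydro-4H-pyran-2-carbaldehyde, via hydroxy ynone 6 (not isolated), via acetal pyranone 7 (not isolated)
Conditions: TsOH·H2O (20 mol%), acetone/H2O 10:1, 50 °C
Reagents that add atoms: water, O
Why: Acid removes the silyl ether, the freed primary hydroxyl closes onto the ynone by 6-endo-dig oxa-Michael addition to give the 2,3-dihydro-4H-pyran-4-one, and the acetal is then hydrolysed to the aldehyde.

Step 4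
Reactants: 8 4-oxo-5,6-dihydro-4H-pyran-2-carbaldehyde
Product: 9 tert-butyl (E)-3-(4-oxo-5,6-dihydro-4H-pyran-2-yl)acrylate
Conditions: Ph3P=CHCO2t-Bu, CH2Cl2, rt
Reagents that add atoms: tert-butyl (triphenylphosphoranylidene)acetate, CC(C)(C)OC(=O)C=P(c1ccccc1)(c1ccccc1)c1ccccc1
Why: Wittig olefination with a stabilised ylide should be E-selective and should touch only the aldehyde, not the vinylogous ester carbonyl.

Step 5
Reactants: 9 tert-butyl (E)-3-(4-oxo-5,6-dihydro-4H-pyran-2-yl)acrylate
Product: 10 tert-butyl (E)-3-(4-chloro-3-formyl-2H-pyran-6-yl)acrylate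
Conditions: POCl3, DMF, CH2Cl2, 0 °C → rt; aq NaOAc
Reagents that add atoms: N,N-dimethylformamide, CN(C)C=O; phosphoryl chloride, O=P(Cl)(Cl)Cl; water, O
Why: Vilsmeier–Haack–Arnold chloroformylation of the ketone α-methylene, as in the conversion of 4-chromanones into 4-chloro-2H-chromene-3-carbaldehydes; the enol-ether carbon is deactivated by the acrylate, and the push–pull 2H-pyran product should be stable.

**C5–C7 fragment**

Step 6
Reactants: 11 (R)-2-(2,2-dimethyl-5-oxo-1,3-dioxolan-4-yl)acetic acid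
Product: 12 (R)-3-hydroxy-4-[methoxy(methyl)amino]-4-oxobutanoic acid
Conditions: MeNH(OMe)·HCl, i-PrMgCl, THF, −20 → 0 °C; aq citric acid
Reagents that add atoms: N,O-dimethylhydroxylamine hydrochloride, CNOC.Cl
Why: The magnesium amide opens the activated dioxolanone at its only electrophilic carbonyl (the acid is protected as its carboxylate) with loss of acetone, giving the Weinreb amide without touching the stereocentre.

Step 7
Reactants: 12 (R)-3-hydroxy-4-[methoxy(methyl)amino]-4-oxobutanoic acid
Product: 14 (R)-3-[(tert-butyldimethylsilyl)oxy]-4-[methoxy(methyl)amino]-4-oxobutanoic acid, via silyl ester 13 (not isolated)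
Conditions: TBSCl (2.5 equiv), imidazole, DMF, rt; then THF/H2O/AcOH, rt
Reagents that add atoms: tert-butyldimethylsilyl chloride, CC(C)(C)[Si](C)(C)Cl
Why: Silylation of the alcohol and the acid followed by selective hydrolysis of the labile silyl ester leaves the secondary silyl ether.

Step 8
Reactants: 14 (R)-3-[(tert-butyldimethylsilyl)oxy]-4-[methoxy(methyl)amino]-4-oxobutanoic acid
Product: 15 (R)-3-[(tert-butyldimethylsilyl)oxy]-4-oxopentanoic acid
Conditions: MeMgBr (3.2 equiv), THF, −40 → 0 °C; aq NH4Cl/HCl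
Reagents that add atoms: methylmagnesium bromide, C[Mg]Br
Why: Weinreb ketone synthesis; the chelated tetrahedral intermediate prevents over-addition and α-epimerisation while the carboxylate is inert.

Step 9
Reactants: 15 (R)-3-[(tert-butyldimethylsilyl)oxy]-4-oxopentanoic acid
Product: 16 1,3-dioxoisoindolin-2-yl (R)-3-[(tert-butyldimethylsilyl)oxy]-4-oxopentanoate
Conditions: N-hydroxyphthalimide, DIC, DMAP (5 mol%), CH2Cl2, 0 °C → rt
Reagents that add atoms: N-hydroxyphthalimide, O=C1c2ccccc2C(=O)N1O
Why: Carbodiimide coupling gives the redox-active N-acyloxyphthalimide under near-neutral conditions that should not epimerise the α-silyloxy ketone.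

**Aryl acid**

Step 10
Reactants: 17 5-methylbenzene-1,2,3-triol
Product: 18 6-methyl-2,2-diphenyl-1,3-benzodioxol-4-ol
Conditions: Ph2CCl2 (1.2 equiv), neat, 170 °C
Reagents that add atoms: dichlorodiphenylmethane, ClC(Cl)(c1ccccc1)c1ccccc1
Why: Ketalisation of two vicinal phenols of a pyrogallol, which by symmetry gives one product and leaves one outer hydroxyl free.

Step 11
Reactants: 18 6-methyl-2,2-diphenyl-1,3-benzodioxol-4-ol
Product: 19 4-hydroxy-6-methyl-2,2-diphenyl-1,3-benzodioxole-5-carbaldehyde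
Conditions: MgCl2, Et3N, paraformaldehyde, MeCN, reflux
Reagents that add atoms: paraformaldehyde (as formaldehyde), C=O
Why: Magnesium-mediated ortho-formylation (Casnati–Skattebøl) is ortho-specific, and the only free ortho carbon is the one between the hydroxyl and the methyl group.

Step 12
Reactants: 19 4-hydroxy-6-methyl-2,2-diphenyl-1,3-benzodioxole-5-carbaldehyde
Product: 20 4-methoxy-6-methyl-2,2-diphenyl-1,3-benzodioxole-5-carbaldehyde
Conditions: MeI, K2CO3, DMF, 40 °C
Reagents that add atoms: iodomethane, CI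
Why: Williamson O-methylation of the only free phenol.

Step 13
Reactants: 20 4-methoxy-6-methyl-2,2-diphenyl-1,3-benzodioxole-5-carbaldehyde
Product: 21 4-methoxy-6-methyl-2,2-diphenyl-1,3-benzodioxole-5-carboxylic acid
Conditions: NaClO2, NaH2PO4, 2-methyl-2-butene, t-BuOH/H2O, rt
Reagents that add atoms: sodium chlorite, [Na+].[O-]Cl=O
Why: Pinnick oxidation converts the hindered aldehyde to the acid, and the alkene scavenger protects the electron-rich ring from chlorination.

**Union and completion**

Step 14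
Reactants: 10 tert-butyl (E)-3-(4-chloro-3-formyl-2H-pyran-6-yl)acrylate; 16 1,3-dioxoisoindolin-2-yl (R)-3-[(tert-butyldimethylsilyl)oxy]-4-oxopentanoate
Product: 23 tert-butyl (E)-3-[(6R,7R)-6-[(tert-butyldimethylsilyl)oxy]-7-hydroxy-7-methyl-8-oxo-5,6,7,8-tetrahydro-1H-isochromen-3-yl]acrylate, via keto-enal 22 (not isolated)
Conditions: NiBr2·diglyme (10 mol%), 4,4′-di-tert-butyl-2,2′-bipyridine (12 mol%), NaI (0.5 equiv), tetrakis(dimethylamino)ethylene (1.5 equiv), DMA, 0 °C → rt; then, same flask, 2-(pentafluorophenyl)-6,7-dihydro-5H-pyrrolo[2,1-c][1,2,4]triazol-2-ium tetrafluoroborate (30 mol%), Et3N (1.0 equiv), rt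
Reagents that add atoms: none
Why: Zerovalent nickel inserts into the vinylogous acid chloride C4a–Cl bond of 10 (assisted by iodide exchange), single-electron reduction of 16 releases CO2, phthalimide anion and the primary C5 radical, and radical capture at nickel followed by reductive elimination forms C4a–C5 to give keto-enal 22 (nickel-catalysed decarboxylative cross-electrophile alkenylation of a redox-active ester). The triazolylidene then adds to the C8 aldehyde, the Breslow intermediate attacks the C7 methyl ketone and the carbene is expelled, forming C7–C8 and the α-ketol (intramolecular crossed aldehyde–ketone benzoin reaction). The cyclohexenone ring closes in the 6-exo-trig mode. C7 is set by the C6 stereocentre: in the chair-like polar Felkin–Anh transition state the silyloxy group is pseudo-equatorial and anti to the incoming C8, the methyl group is equatorial and the new hydroxyl axial, that is cis to the C6 oxygen (7R). The step needs coupling at C–Cl instead of radical addition to the acrylate (capture at nickel should outrun addition to a β-substituted acrylate), benzoin instead of homoenolate or Stetter chemistry (C4a is fully substituted and no acceptor lies within reach of C8), and no loss of the C6 configuration (weak amine base; the silyl ether is a poor leaving group, so vinylogous elimination is not expected).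

Step 15
Reactants: 23 tert-butyl (E)-3-[(6R,7R)-6-[(tert-butyldimethylsilyl)oxy]-7-hydroxy-7-methyl-8-oxo-5,6,7,8-tetrahydro-1H-isochromen-3-yl]acrylate
Product: 24 tert-butyl (E)-3-[(6R,7R)-6,7-dihydroxy-7-methyl-8-oxo-5,6,7,8-tetrahydro-1H-isochromen-3-yl]acrylate
Conditions: HF·pyridine, THF/pyridine, 0 °C → rt
Reagents that add atoms: none
Why: Buffered fluoride desilylation avoids the basic conditions that could trigger α-ketol rearrangement or elimination and leaves the tert-butyl ester and dienyl ether intact.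

Step 16
Reactants: 24 tert-butyl (E)-3-[(6R,7R)-6,7-dihydroxy-7-methyl-8-oxo-5,6,7,8-tetrahydro-1H-isochromen-3-yl]acrylate; 21 4-methoxy-6-methyl-2,2-diphenyl-1,3-benzodioxole-5-carboxylic acid
Product: 26 (6R,7R)-3-[(E)-3-tert-butoxy-3-oxoprop-1-en-1-yl]-7-hydroxy-7-methyl-8-oxo-5,6,7,8-tetrahydro-1H-isochromen-6-yl 4-methoxy-6-methyl-2,2-diphenyl-1,3-benzodioxole-5-carboxylate, via acid chloride 25 (not isolated)
Conditions: 21, 1-chloro-N,N,2-trimethylprop-1-en-1-amine, CH2Cl2, 0 °C → rt; then 24, pyridine, DMAP (20 mol%), CH2Cl2, 0 °C → rt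
Reagents that add atoms: none
Why: The acid chloride is made under neutral conditions that spare the ketal, and DMAP-catalysed acylation should select the secondary C6 hydroxyl over the tertiary C7 hydroxyl with retention at C6.

Step 17
Reactants: 26 (6R,7R)-3-[(E)-3-tert-butoxy-3-oxoprop-1-en-1-yl]-7-hydroxy-7-methyl-8-oxo-5,6,7,8-tetrahydro-1H-isochromen-6-yl 4-methoxy-6-methyl-2,2-diphenyl-1,3-benzodioxole-5-carboxylate
Product: 27 (E)-3-[(6R,7R)-6-[(3,4-dihydroxy-2-methoxy-6-methylbenzoyl)oxy]-7-hydroxy-7-methyl-8-oxo-5,6,7,8-tetrahydro-1H-isochromen-3-yl]acrylic acid (CNP0446308.2)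
Conditions: TFA/CH2Cl2 1:2, H2O (10 equiv), 0 °C → rt
Reagents that add atoms: none
Why: Acidolysis cleaves the tert-butyl ester and the diphenylmethylene ketal in one operation without base, so the base-sensitive C6 acyloxy group and the hindered aryl ester should survive.

**Compound list**

1 | 3-[(tert-butyldimethylsilyl)oxy]propanal | O=CCCO[Si](C)(C)C(C)(C)C | starting material
2 | 3,3-diethoxyprop-1-yne | C#CC(OCC)OCC | starting material
3 | lithium 3,3-diethoxyprop-1-yn-1-ide | [Li]C#CC(OCC)OCC | intermediate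
4 | 1-[(tert-butyldimethylsilyl)oxy]-6,6-diethoxyhex-4-yn-3-ol (racemic) | CCOC(OCC)C#CC(O)CCO[Si](C)(C)C(C)(C)C | intermediate
5 | 1-[(tert-butyldimethylsilyl)oxy]-6,6-diethoxyhex-4-yn-3-one | CCOC(OCC)C#CC(=O)CCO[Si](C)(C)C(C)(C)C | intermediate
6 | 6,6-diethoxy-1-hydroxyhex-4-yn-3-one | CCOC(OCC)C#CC(=O)CCO | intermediate
7 | 6-(diethoxymethyl)-2,3-dihydro-4H-pyran-4-one | CCOC(OCC)C1=CC(=O)CCO1 | intermediate
8 | 4-oxo-5,6-dihydro-4H-pyran-2-carbaldehyde | O=CC1=CC(=O)CCO1 | intermediate
9 | tert-butyl (E)-3-(4-oxo-5,6-dihydro-4H-pyran-2-yl)acrylate | O=C1CCOC(/C=C/C(=O)OC(C)(C)C)=C1 | intermediate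
10 | tert-butyl (E)-3-(4-chloro-3-formyl-2H-pyran-6-yl)acrylate | O=CC1=C(Cl)C=C(/C=C/C(=O)OC(C)(C)C)OC1 | intermediate
11 | (R)-2-(2,2-dimethyl-5-oxo-1,3-dioxolan-4-yl)acetic acid | CC1(C)O[C@H](CC(=O)O)C(=O)O1 | starting material
12 | (R)-3-hydroxy-4-[methoxy(methyl)amino]-4-oxobutanoic acid | CON(C)C(=O)[C@H](O)CC(=O)O | intermediate
13 | tert-butyldimethylsilyl (R)-3-[(tert-butyldimethylsilyl)oxy]-4-[methoxy(methyl)amino]-4-oxobutanoate | CON(C)C(=O)[C@H](O[Si](C)(C)C(C)(C)C)CC(=O)O[Si](C)(C)C(C)(C)C | intermediate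
14 | (R)-3-[(tert-butyldimethylsilyl)oxy]-4-[methoxy(methyl)amino]-4-oxobutanoic acid | CON(C)C(=O)[C@H](O[Si](C)(C)C(C)(C)C)CC(=O)O | intermediate
15 | (R)-3-[(tert-butyldimethylsilyl)oxy]-4-oxopentanoic acid | CC(=O)[C@H](O[Si](C)(C)C(C)(C)C)CC(=O)O | intermediate
16 | 1,3-dioxoisoindolin-2-yl (R)-3-[(tert-butyldimethylsilyl)oxy]-4-oxopentanoate | CC(=O)[C@H](O[Si](C)(C)C(C)(C)C)CC(=O)ON1C(=O)c2ccccc2C1=O | intermediate
17 | 5-methylbenzene-1,2,3-triol | Cc1cc(O)c(O)c(O)c1 | starting material
18 | 6-methyl-2,2-diphenyl-1,3-benzodioxol-4-ol | Cc1cc(O)c2OC(c3ccccc3)(c3ccccc3)Oc2c1 | intermediate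
19 | 4-hydroxy-6-methyl-2,2-diphenyl-1,3-benzodioxole-5-carbaldehyde | Cc1cc2OC(c3ccccc3)(c3ccccc3)Oc2c(O)c1C=O | intermediate
20 | 4-methoxy-6-methyl-2,2-diphenyl-1,3-benzodioxole-5-carbaldehyde | COc1c(C=O)c(C)cc2OC(c3ccccc3)(c3ccccc3)Oc12 | intermediate
21 | 4-methoxy-6-methyl-2,2-diphenyl-1,3-benzodioxole-5-carboxylic acid | COc1c(C(=O)O)c(C)cc2OC(c3ccccc3)(c3ccccc3)Oc12 | intermediate
22 | tert-butyl (E)-3-{4-[(R)-2-[(tert-butyldimethylsilyl)oxy]-3-oxobutyl]-3-formyl-2H-pyran-6-yl}acrylate | CC(=O)[C@H](O[Si](C)(C)C(C)(C)C)CC1=C(C=O)COC(/C=C/C(=O)OC(C)(C)C)=C1 | intermediate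
23 | tert-butyl (E)-3-[(6R,7R)-6-[(tert-butyldimethylsilyl)oxy]-7-hydroxy-7-methyl-8-oxo-5,6,7,8-tetrahydro-1H-isochromen-3-yl]acrylate | CC(C)(C)[Si](C)(C)O[C@@H]1CC2=C(COC(/C=C/C(=O)OC(C)(C)C)=C2)C(=O)[C@]1(C)O | intermediate
24 | tert-butyl (E)-3-[(6R,7R)-6,7-dihydroxy-7-methyl-8-oxo-5,6,7,8-tetrahydro-1H-isochromen-3-yl]acrylate | O[C@@H]1CC2=C(COC(/C=C/C(=O)OC(C)(C)C)=C2)C(=O)[C@]1(C)O | intermediate
25 | 4-methoxy-6-methyl-2,2-diphenyl-1,3-benzodioxole-5-carbonyl chloride | COc1c(C(Cl)=O)c(C)cc2OC(c3ccccc3)(c3ccccc3)Oc12 | intermediate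
26 | (6R,7R)-3-[(E)-3-tert-butoxy-3-oxoprop-1-en-1-yl]-7-hydroxy-7-methyl-8-oxo-5,6,7,8-tetrahydro-1H-isochromen-6-yl 4-methoxy-6-methyl-2,2-diphenyl-1,3-benzodioxole-5-carboxylate | COc1c(C(=O)O[C@@H]4CC5=C(COC(/C=C/C(=O)OC(C)(C)C)=C5)C(=O)[C@]4(C)O)c(C)cc2OC(c3ccccc3)(c3ccccc3)Oc12 | intermediate
27 | (E)-3-[(6R,7R)-6-[(3,4-dihydroxy-2-methoxy-6-methylbenzoyl)oxy]-7-hydroxy-7-methyl-8-oxo-5,6,7,8-tetrahydro-1H-isochromen-3-yl]acrylic acid | COc1c(O)c(O)cc(C)c1C(=O)O[C@@H]1CC2=C(COC(/C=C/C(=O)O)=C2)C(=O)[C@]1(C)O | target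

Total step count: 17. Longest linear sequence: 9 steps (steps 1–5 and 14–17).

**Steps most likely to fail**

Step 14. In the telescoped second stage the carbene may be sequestered by nickel, the keto-enal may undergo base-induced aldol closure or C6 epimerisation before the benzoin ring closure, or facial selectivity at C7 may be poor.

Step 5. Formylation may occur at the enol-ether carbon instead of the α-methylene, or the acidic medium may cleave the tert-butyl ester. The fallback sets out from 9: condensation with N,N-dimethylformamide dimethyl acetal (toluene, 90 °C) at the ketone α-methylene under neutral conditions gives the enaminone F1. Oxalyl chloride (CH2Cl2, −20 °C) converts F1 to the chloro-iminium chloride F2, and hydrolysis with aq NaOAc returns to the route at 10.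

Step 16. Acylation of the hindered C6 hydroxyl by the di-ortho-substituted acyl chloride may be slow, allowing base-induced vinylogous elimination or competing acylation at C7. The fallback sets out from 24: Bu2SnO (toluene, reflux, water removal) gives the dibutylstannylene acetal F3. This is acylated at the secondary oxygen by acid chloride 25 (made from 21 as in step 16) at rt without amine base, returning to the route at 26.

Further compounds
F1 | step 5 | tert-butyl (E)-3-{3-[(E)-(dimethylamino)methylene]-4-oxo-3,4-dihydro-2H-pyran-6-yl}acrylate | CN(C)/C=C1/C(=O)C=C(/C=C/C(=O)OC(C)(C)C)OC1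
F2 | step 5 | N-{[6-((E)-3-tert-butoxy-3-oxoprop-1-en-1-yl)-4-chloro-2H-pyran-3-yl]methylene}-N-methylmethanaminium chloride | C[N+](C)=CC1=C(Cl)C=C(/C=C/C(=O)OC(C)(C)C)OC1.[Cl-]
F3 | step 16 | 6,7-O-dibutylstannylene acetal of 24 | CCCC[Sn]1(CCCC)O[C@@H]2CC3=C(COC(/C=C/C(=O)OC(C)(C)C)=C3)C(=O)[C@]2(C)O1
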